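**Plan**
1. Retrosynthetic cuts: the two aryl O–Si bonds; C9''–N (auxiliary) and C7''–C8'' (aldol); O4'–C8'' (phenol alkylation); in the furofuran C8–C8' and O–C7' (one operation); O–C9' of the C7–O–C9' ether; C7–C8 and C7'–C8' (vinyl additions to syringaldehyde and vanillin).
2. Enabling feature: C8 and C8' each lie β to a ring oxygen (O on C9, O on C9'), and C8' is bonded to C7', the benzylic carbon of ring B. C8 can therefore start as a radical from a C8–C9 epoxide, C8'=C7' can act as a styrene acceptor, and the C9 oxygen released from the epoxide can close onto C7'.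
3. Forward order: the ring C epoxy alcohol and the ring B cinnamyl bromide are joined as the C7–O–C9' ether; both tetrahydrofuran rings then form in one flask (first C7–O–C9'–C8'–C8, then C8–C9–O–C7'–C8'); the ring B phenol is freed and given a glycolyl imide; the chain C9''–C8''–C7''–ring A is completed by aldol addition, reduction and desilylation.
4. Stereochemistry: C7 from a Sharpless kinetic resolution; C8, C8' and C7' relayed from C7 in the cascade; C8'' and C7'' from (R)-4-benzyl-2-oxazolidinone in an Evans syn aldol.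

Key step: step 8

Remark (numbering): ring C is the syringyl ring with C7–C8–C9, ring B the central guaiacyl ring with C7'–C8'–C9', ring A the terminal guaiacyl ring with C7''–C8''–C9''. Read from its SMILES, the target is (7R,8S,7'R,8'S,7''S,8''S): a furofuran with both aryl groups on the convex face and a threo arylglycerol ether.
Remark (assumption): in the Sharpless kinetic resolution the aryl group of 4 is taken to behave like the alkyl group of an alkyl vinyl carbinol, so that L-(+)-DIPT selects the (R)-enantiomer of 4.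
Remark (notation): in SMILES of titanium species the cyclopentadienyl ligands are drawn as sigma-bonded C5H5 groups.

**Route**

Step 1
Reactants: 1 syringaldehyde (4-hydroxy-3,5-dimethoxybenzaldehyde)
Product: 2 3,5-dimethoxy-4-(triisopropylsilyloxy)benzaldehyde
Conditions: TIPSCl, imidazole, DMAP (cat.), DMF, rt
Reagents that add atoms: triisopropylsilyl chloride, CC(C)[Si](Cl)(C(C)C)C(C)C
Why: Imidazole-promoted O-silylation of the phenol (silyl ether formation) should go cleanly, and the bulky triisopropylsilyl group is chosen because it should survive the Grignard reagent, NaH, K2CO3 and LiBH4 used later and falls to fluoride at the end.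

Step 2
Reactants: 2 3,5-dimethoxy-4-(triisopropylsilyloxy)benzaldehyde; 3 vinylmagnesium bromide
Product: 4 rac-1-[3,5-dimethoxy-4-(triisopropylsilyloxy)phenyl]prop-2-en-1-ol
Conditions: THF, −78 → 0 °C; H2O quench
Reagents that add atoms: none
Why: Grignard addition of the vinyl group to the aldehyde forms the C7–C8 bond and gives the racemic aryl vinyl carbinol that the next step resolves, so no stereocontrol is needed here.

Step 3
Reactants: 4 rac-1-[3,5-dimethoxy-4-(triisopropylsilyloxy)phenyl]prop-2-en-1-ol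
Product: 5 (S)-[3,5-dimethoxy-4-(triisopropylsilyloxy)phenyl][(2R)-oxiran-2-yl]methanol (erythro epoxy alcohol)
Conditions: Ti(OiPr)4 (0.15 equiv), L-(+)-DIPT (0.2 equiv), t-BuOOH (0.45 equiv), 4 Å MS, CH2Cl2, −20 °C
Reagents that add atoms: tert-butyl hydroperoxide, CC(C)(C)OO
Why: Sharpless kinetic resolution: with the Ti(OiPr)4/L-(+)-DIPT catalyst only the (R)-enantiomer of 4 should be epoxidised at a useful rate, on the vinyl face that gives the erythro epoxy alcohol, so that C7 is fixed by enantiomer selection (C8 is of no later consequence) while the unreacted (S)-enantiomer of 4 is removed by chromatography.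

Step 4
Reactants: 6 vanillin (4-hydroxy-3-methoxybenzaldehyde)
Product: 7 4-(allyloxy)-3-methoxybenzaldehyde
Conditions: allyl bromide, K2CO3, acetone, reflux
Reagents that add atoms: allyl bromide, C=CCBr
Why: Williamson ether synthesis on the phenoxide; the allyl group is chosen because zerovalent palladium removes it later under neutral conditions, without the hydrogenolysis that would endanger the benzylic C–O bonds of the furofuran.

Step 5
Reactants: 7 4-(allyloxy)-3-methoxybenzaldehyde; 3 vinylmagnesium bromide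
Product: 8 rac-1-[4-(allyloxy)-3-methoxyphenyl]prop-2-en-1-ol
Conditions: THF, 0 °C; H2O quench
Reagents that add atoms: none
Why: Grignard addition to the aldehyde installs the chain C7'–C8'–C9' of ring B as a secondary allylic alcohol whose stereocentre is erased in the next step.

Step 6
Reactants: 8 rac-1-[4-(allyloxy)-3-methoxyphenyl]prop-2-en-1-ol
Product: 9 (E)-1-(allyloxy)-4-(3-bromoprop-1-en-1-yl)-2-methoxybenzene
Conditions: PBr3 (0.4 equiv), Et2O, 0 °C; used at once without chromatography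
Reagents that add atoms: phosphorus tribromide, BrP(Br)Br
Why: Bromination with allylic transposition (SN2'-type substitution of the bromophosphite) should place bromine on the terminal carbon C9' because the conjugated E-cinnamyl bromide is the thermodynamically favoured allylic isomer.

Step 7
Reactants: 5 (S)-[3,5-dimethoxy-4-(triisopropylsilyloxy)phenyl][(2R)-oxiran-2-yl]methanol; 9 (E)-1-(allyloxy)-4-(3-bromoprop-1-en-1-yl)-2-methoxybenzene
Product: 11 (2R)-2-[(S)-{[(2E)-3-(4-allyloxy-3-methoxyphenyl)prop-2-en-1-yl]oxy}{3,5-dimethoxy-4-(triisopropylsilyloxy)phenyl}methyl]oxirane, via NaO–C7 alkoxide 10 (not isolated)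
Conditions: NaH, THF/DMF, 0 °C; then 9, Bu4NI (cat.), 0 °C → rt
Reagents that add atoms: none
Why: Williamson ether synthesis between the C7 alkoxide and the primary allylic bromide forms the C7–O–C9' ether without touching a stereocentre, iodide catalysis and low temperature keeping alkylation faster than epoxide migration (Payne rearrangement).

Step 8
Reactants: 11 (2R)-2-[(S)-{[(2E)-3-(4-allyloxy-3-methoxyphenyl)prop-2-en-1-yl]oxy}{3,5-dimethoxy-4-(triisopropylsilyloxy)phenyl}methyl]oxirane
Product: 14 (1R,3aS,4R,6aS)-1-[4-(allyloxy)-3-methoxyphenyl]-4-[3,5-dimethoxy-4-(triisopropylsilyloxy)phenyl]tetrahydro-1H,3H-furo[3,4-c]furan (7R 8S 7'R 8'S in lignan numbering), via C7'–TiCp2Cl C9–OTiCp2Cl tetrahydrofuran 12 (not isolated), via C7' iodide C9–OTiCp2Cl tetrahydrofuran 13 (not isolated)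
Conditions: Cp2TiCl (2.5 equiv; from Cp2TiCl2, Zn dust, THF, rt; filtered), slow addition, THF, rt; then I2, THF, rt → 60 °C
Reagents that add atoms: none
Why: Cp2TiCl (trivalent titanium) transfers one electron to the terminal epoxide and cleaves the C8–O bond, which gives the secondary C8 radical with C9–O held on titanium; this radical adds 5-exo-trig to C8' of the ring B styrene (C8–C8' bond, first tetrahydrofuran ring C7–O–C9'–C8'–C8) and the benzylic C7' radical so formed is captured by a second Cp2TiCl as 12. Iodine then converts the C7'–Ti bond into the easily ionised benzylic iodide 13, and the C9–O–Ti alkoxide displaces iodide in a 5-exo-tet closure (O–C7' bond, second tetrahydrofuran ring). The closest known reaction type is the Cp2TiCl-mediated reductive opening of epoxides with radical cyclisation onto a tethered alkene, used on epoxy allyl ethers with an iodine-induced second ether closure. C8 and C8' are set relative to the preset C7 in the chair-like 5-exo transition state, in which the ring C aryl group lies pseudo-equatorial so that C9 comes out trans to it and the C7' arm cis to C9; C7' is set in the second closure, where only the cis-fused bicycle can form and ring B takes the convex face. The step needs homolysis toward the secondary radical (secured by the terminal epoxide), cyclisation faster than reduction of the C8 radical by further Cp2TiCl (secured by the conjugated styrene acceptor and slow addition of the reagent) and tolerance of the allyl aryl ether and the silyl ether (neither should react with trivalent titanium or iodine under these conditions). The C8 configuration of 11 is lost in the planar radical, so only C7 has to be defined beforehand.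

Step 9
Reactants: 14 (1R,3aS,4R,6aS)-1-[4-(allyloxy)-3-methoxyphenyl]-4-[3,5-dimethoxy-4-(triisopropylsilyloxy)phenyl]tetrahydro-1H,3H-furo[3,4-c]furan
Product: 15 4-{(1R,3aS,4R,6aS)-4-[3,5-dimethoxy-4-(triisopropylsilyloxy)phenyl]tetrahydro-1H,3H-furo[3,4-c]furan-1-yl}-2-methoxyphenol
Conditions: Pd(PPh3)4 (cat.), morpholine, THF, rt
Reagents that add atoms: none
Why: Tsuji–Trost-type deallylation: zerovalent palladium ionises the allyl aryl ether and morpholine captures the allyl fragment, which should free the ring B phenol while the silyl ether and the benzylic ethers of the furofuran are left alone.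

Step 10
Reactants: 16 (R)-4-benzyl-2-oxazolidinone; 17 bromoacetyl bromide
Product: 19 (R)-4-benzyl-3-(bromoacetyl)oxazolidin-2-one, via N-lithio oxazolidinone 18 (not isolated)
Conditions: n-BuLi, THF, −78 °C; then 17, −78 → 0 °C
Reagents that add atoms: none
Why: N-Acylation of the lithiated oxazolidinone with the acid bromide is the standard entry to haloacetyl imides, the acyl bromide reacting far faster than the alkyl bromide, and the auxiliary stereocentre is not involved.

Step 11
Reactants: 15 4-{(1R,3aS,4R,6aS)-4-[3,5-dimethoxy-4-(triisopropylsilyloxy)phenyl]tetrahydro-1H,3H-furo[3,4-c]furan-1-yl}-2-methoxyphenol; 19 (R)-4-benzyl-3-(bromoacetyl)oxazolidin-2-one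
Product: 20 (R)-4-benzyl-3-{[4-((1R,3aS,4R,6aS)-4-{3,5-dimethoxy-4-(triisopropylsilyloxy)phenyl}tetrahydro-1H,3H-furo[3,4-c]furan-1-yl)-2-methoxyphenoxy]acetyl}oxazolidin-2-one
Conditions: K2CO3, acetone, rt
Reagents that add atoms: none
Why: Williamson-type O-alkylation: the phenoxide displaces the activated α-bromide of the imide by SN2, which attaches the unit C8''–C9'' to O4' together with the auxiliary under conditions too mild to cleave the imide or the silyl ether.

Step 12
Reactants: 6 vanillin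
Product: 21 3-methoxy-4-(triisopropylsilyloxy)benzaldehyde
Conditions: TIPSCl, imidazole, DMF, rt
Reagents that add atoms: triisopropylsilyl chloride, CC(C)[Si](Cl)(C(C)C)C(C)C
Why: O-Silylation of the phenol, the same silyl group being used on rings A and C so that one fluoride treatment at the end removes both.

Step 13
Reactants: 20 (R)-4-benzyl-3-{[4-((1R,3aS,4R,6aS)-4-{3,5-dimethoxy-4-(triisopropylsilyloxy)phenyl}tetrahydro-1H,3H-furo[3,4-c]furan-1-yl)-2-methoxyphenoxy]acetyl}oxazolidin-2-one; 21 3-methoxy-4-(triisopropylsilyloxy)benzaldehyde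
Product: 24 (R)-4-benzyl-3-[(2R,3S)-3-hydroxy-3-{3-methoxy-4-(triisopropylsilyloxy)phenyl}-2-{4-[(1R,3aS,4R,6aS)-4-{3,5-dimethoxy-4-(triisopropylsilyloxy)phenyl}tetrahydro-1H,3H-furo[3,4-c]furan-1-yl]-2-methoxyphenoxy}propanoyl]oxazolidin-2-one (syn aldol adduct), via Z-dibutylboron enolate 22 (not isolated), via dibutylboron aldolate 23 (not isolated)
Conditions: Bu2BOTf, iPr2NEt, CH2Cl2, −78 → 0 °C; then 21, −78 → 0 °C; then pH 7 buffer, MeOH, H2O2, 0 °C
Reagents that add atoms: none
Why: Evans syn aldol reaction: the Z-dibutylboron enolate 22 should add to the aldehyde through a closed six-membered chair transition state on the enolate face turned away from the benzyl group of the (R)-auxiliary, which sets C8'' and C7'' together as the (2R,3S) syn adduct, the threo arrangement that reads (7''S,8''S) once the acyl carbon has become CH2OH.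

Step 14
Reactants: 24 syn aldol adduct
Product: 25 (1S,2S)-1-[3-methoxy-4-(triisopropylsilyloxy)phenyl]-2-[4-((1R,3aS,4R,6aS)-4-{3,5-dimethoxy-4-(triisopropylsilyloxy)phenyl}tetrahydro-1H,3H-furo[3,4-c]furan-1-yl)-2-methoxyphenoxy]propane-1,3-diol
Conditions: LiBH4, H2O (1 equiv), THF, 0 °C
Reagents that add atoms: none
Why: Reductive cleavage of the imide with LiBH4 (hydride reduction of the activated exocyclic carbonyl) should give the primary C9'' alcohol and release the auxiliary without touching C8'' or the silyl ethers.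

Step 15
Reactants: 25 bis-silylated diol
Product: 26 (1S,2S)-1-(4-hydroxy-3-methoxyphenyl)-2-{4-[(1R,3aS,4R,6aS)-4-(4-hydroxy-3,5-dimethoxyphenyl)tetrahydro-1H,3H-furo[3,4-c]furan-1-yl]-2-methoxyphenoxy}propane-1,3-diol (target)
Conditions: Bu4NF, AcOH, THF, 0 °C → rt
Reagents that add atoms: none
Why: Fluoride-mediated desilylation of both aryl silyl ethers, buffered with acetic acid so that the phenoxides formed do not open the benzylic ethers through quinone methides, should give the target with all six stereocentres unchanged.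

**Compound list**
1 | syringaldehyde (4-hydroxy-3,5-dimethoxybenzaldehyde) | COc1cc(C=O)cc(OC)c1O | starting material
2 | 3,5-dimethoxy-4-(triisopropylsilyloxy)benzaldehyde | COc1cc(C=O)cc(OC)c1O[Si](C(C)C)(C(C)C)C(C)C | intermediate
3 | vinylmagnesium bromide | C=C[Mg]Br | starting material
4 | rac-1-[3,5-dimethoxy-4-(triisopropylsilyloxy)phenyl]prop-2-en-1-ol | C=CC(O)c1cc(OC)c(O[Si](C(C)C)(C(C)C)C(C)C)c(OC)c1 | intermediate
5 | (S)-[3,5-dimethoxy-4-(triisopropylsilyloxy)phenyl][(2R)-oxiran-2-yl]methanol (erythro) | O[C@H]([C@H]1CO1)c1cc(OC)c(O[Si](C(C)C)(C(C)C)C(C)C)c(OC)c1 | intermediate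
6 | vanillin (4-hydroxy-3-methoxybenzaldehyde) | COc1cc(C=O)ccc1O | starting material
7 | 4-(allyloxy)-3-methoxybenzaldehyde | C=CCOc1ccc(C=O)cc1OC | intermediate
8 | rac-1-[4-(allyloxy)-3-methoxyphenyl]prop-2-en-1-ol | C=CCOc1ccc(C(O)C=C)cc1OC | intermediate
9 | (E)-1-(allyloxy)-4-(3-bromoprop-1-en-1-yl)-2-methoxybenzene | C=CCOc1ccc(/C=C/CBr)cc1OC | intermediate
10 | sodium (S)-[3,5-dimethoxy-4-(triisopropylsilyloxy)phenyl][(2R)-oxiran-2-yl]methanolate | [Na+].[O-][C@H]([C@H]1CO1)c1cc(OC)c(O[Si](C(C)C)(C(C)C)C(C)C)c(OC)c1 | intermediate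
11 | (2R)-2-[(S)-{[(2E)-3-(4-allyloxy-3-methoxyphenyl)prop-2-en-1-yl]oxy}{3,5-dimethoxy-4-(triisopropylsilyloxy)phenyl}methyl]oxirane | C=CCOc1ccc(/C=C/CO[C@H]([C@H]2CO2)c2cc(OC)c(O[Si](C(C)C)(C(C)C)C(C)C)c(OC)c2)cc1OC | intermediate
12 | 2,3-trans-3,4-cis tetrahydrofuran with the ring C aryl group on C7, CH2–O–TiCp2Cl on C8 and CH(TiCp2Cl)(4-allyloxy-3-methoxyphenyl) on C8' (C7' not defined) | COc1cc([C@@H]2OC[C@@H](C([Ti](Cl)(C3C=CC=C3)C3C=CC=C3)c3ccc(OCC=C)c(OC)c3)[C@H]2CO[Ti](Cl)(C2C=CC=C2)C2C=CC=C2)cc(OC)c1O[Si](C(C)C)(C(C)C)C(C)C | intermediate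
13 | the same tetrahydrofuran with CH(I)(4-allyloxy-3-methoxyphenyl) on C8' and CH2–O–TiCp2Cl on C8 | COc1cc([C@@H]2OC[C@@H](C(I)c3ccc(OCC=C)c(OC)c3)[C@H]2CO[Ti](Cl)(C2C=CC=C2)C2C=CC=C2)cc(OC)c1O[Si](C(C)C)(C(C)C)C(C)C | intermediate
14 | (1R,3aS,4R,6aS)-1-[4-(allyloxy)-3-methoxyphenyl]-4-[3,5-dimethoxy-4-(triisopropylsilyloxy)phenyl]tetrahydro-1H,3H-furo[3,4-c]furan | C=CCOc1ccc([C@@H]2OC[C@@H]3[C@H]2CO[C@H]3c2cc(OC)c(O[Si](C(C)C)(C(C)C)C(C)C)c(OC)c2)cc1OC | intermediate
15 | 4-{(1R,3aS,4R,6aS)-4-[3,5-dimethoxy-4-(triisopropylsilyloxy)phenyl]tetrahydro-1H,3H-furo[3,4-c]furan-1-yl}-2-methoxyphenol | Oc1ccc([C@@H]2OC[C@@H]3[C@H]2CO[C@H]3c2cc(OC)c(O[Si](C(C)C)(C(C)C)C(C)C)c(OC)c2)cc1OC | intermediate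
16 | (R)-4-benzyl-2-oxazolidinone | O=C1N[C@H](Cc2ccccc2)CO1 | starting material
17 | bromoacetyl bromide | BrCC(Br)=O | starting material
18 | N-lithio-(R)-4-benzyl-2-oxazolidinone | O=C1N([Li])[C@H](Cc2ccccc2)CO1 | intermediate
19 | (R)-4-benzyl-3-(bromoacetyl)oxazolidin-2-one | O=C1N(C(=O)CBr)[C@H](Cc2ccccc2)CO1 | intermediate
20 | (R)-4-benzyl-3-{[4-((1R,3aS,4R,6aS)-4-{3,5-dimethoxy-4-(triisopropylsilyloxy)phenyl}tetrahydro-1H,3H-furo[3,4-c]furan-1-yl)-2-methoxyphenoxy]acetyl}oxazolidin-2-one | O=C1N(C(=O)COc2ccc([C@@H]3OC[C@@H]4[C@H]3CO[C@H]4c3cc(OC)c(O[Si](C(C)C)(C(C)C)C(C)C)c(OC)c3)cc2OC)[C@H](Cc2ccccc2)CO1 | intermediate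
21 | 3-methoxy-4-(triisopropylsilyloxy)benzaldehyde | COc1cc(C=O)ccc1O[Si](C(C)C)(C(C)C)C(C)C | intermediate
22 | Z-dibutylboron enolate of 20 | CCCCB(CCCC)O/C(=C\Oc1ccc([C@@H]2OC[C@@H]3[C@H]2CO[C@H]3c2cc(OC)c(O[Si](C(C)C)(C(C)C)C(C)C)c(OC)c2)cc1OC)N1C(=O)OC[C@H]1Cc1ccccc1 | intermediate
23 | dibutylboron aldolate of 24 (Bu2B on O7'') | COc1cc([C@H](OB(CCCC)CCCC)[C@H](C(=O)N2C(=O)OC[C@H]2Cc2ccccc2)Oc2ccc([C@@H]3OC[C@@H]4[C@H]3CO[C@H]4c3cc(OC)c(O[Si](C(C)C)(C(C)C)C(C)C)c(OC)c3)cc2OC)ccc1O[Si](C(C)C)(C(C)C)C(C)C | intermediate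
24 | (R)-4-benzyl-3-[(2R,3S)-3-hydroxy-3-{3-methoxy-4-(triisopropylsilyloxy)phenyl}-2-{4-[(1R,3aS,4R,6aS)-4-{3,5-dimethoxy-4-(triisopropylsilyloxy)phenyl}tetrahydro-1H,3H-furo[3,4-c]furan-1-yl]-2-methoxyphenoxy}propanoyl]oxazolidin-2-one | COc1cc([C@H](O)[C@H](C(=O)N2C(=O)OC[C@H]2Cc2ccccc2)Oc2ccc([C@@H]3OC[C@@H]4[C@H]3CO[C@H]4c3cc(OC)c(O[Si](C(C)C)(C(C)C)C(C)C)c(OC)c3)cc2OC)ccc1O[Si](C(C)C)(C(C)C)C(C)C | intermediate
25 | (1S,2S)-1-[3-methoxy-4-(triisopropylsilyloxy)phenyl]-2-[4-((1R,3aS,4R,6aS)-4-{3,5-dimethoxy-4-(triisopropylsilyloxy)phenyl}tetrahydro-1H,3H-furo[3,4-c]furan-1-yl)-2-methoxyphenoxy]propane-1,3-diol | COc1cc([C@H](O)[C@H](CO)Oc2ccc([C@@H]3OC[C@@H]4[C@H]3CO[C@H]4c3cc(OC)c(O[Si](C(C)C)(C(C)C)C(C)C)c(OC)c3)cc2OC)ccc1O[Si](C(C)C)(C(C)C)C(C)C | intermediate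
26 | (1S,2S)-1-(4-hydroxy-3-methoxyphenyl)-2-{4-[(1R,3aS,4R,6aS)-4-(4-hydroxy-3,5-dimethoxyphenyl)tetrahydro-1H,3H-furo[3,4-c]furan-1-yl]-2-methoxyphenoxy}propane-1,3-diol | COc1cc([C@H](O)[C@H](CO)Oc2ccc([C@@H]3OC[C@@H]4[C@H]3CO[C@H]4c3cc(OC)c(O)c(OC)c3)cc2OC)ccc1O | target

**Step count and risks**

Total: 15 steps. Longest linear sequence: 10 steps (1, 2, 3, 7, 8, 9, 11, 13, 14, 15 from syringaldehyde; equally 4, 5, 6, 7, 8, 9, 11, 13, 14, 15 from vanillin).

The three steps most likely to fail: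

1. Step 8. The C8 radical may be reduced by a second Cp2TiCl before it cyclises, which ends in β-elimination to an allylic alcohol. The 5-exo closure may also give too little of the isomer with C9 cis to the C7' arm, and after iodine addition elimination may compete with ether closure. Fallback, from 11 back to 14: the cyclisation is run without iodine and quenched with dilute acid so that the C7'–Ti bond of 12 is protonated, which should give {(2R,3S,4S)-4-[4-(allyloxy)-3-methoxybenzyl]-2-[3,5-dimethoxy-4-(triisopropylsilyloxy)phenyl]tetrahydrofuran-3-yl}methanol F1. The second ring is then closed oxidatively with DDQ (CH2Cl2, 0 °C), which removes hydride from the ring B benzylic CH2 so that the C9 hydroxyl captures the cation on the convex face and gives 14.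

2. Step 3. Epoxidation of the monosubstituted vinyl group is slow, so the titanium Lewis acid may open or ionise the electron-rich benzylic epoxy alcohol. The rate difference between the two enantiomers may also be too small to give a highly enriched epoxy alcohol at useful conversion. Fallback, from 4 back to 5: acylative enzymatic resolution with immobilised Candida antarctica lipase B and vinyl acetate (MTBE, rt) should acylate the (R)-alcohol selectively and give (R)-1-[3,5-dimethoxy-4-(triisopropylsilyloxy)phenyl]prop-2-en-1-yl acetate F2. iBu2AlH at −78 °C then frees (R)-1-[3,5-dimethoxy-4-(triisopropylsilyloxy)phenyl]prop-2-en-1-ol F3. Hydroxyl-directed epoxidation of F3 with VO(acac)2 and t-BuOOH should give 5 together with its C8 epimer, (S)-[3,5-dimethoxy-4-(triisopropylsilyloxy)phenyl][(2S)-oxiran-2-yl]methanol F4, which is separated; F4 would lead to the same furofuran because C8 becomes planar in step 8.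

3. Step 7. The electron-rich cinnamyl bromide 9 may ionise or polymerise before it alkylates, and alkoxide 10 may shift its epoxide to C7–C8 (Payne rearrangement) so that the ether forms at O9. Fallback, from 5 back to 15: alkoxide 10 is alkylated with allyl bromide, a stable and fast electrophile, to give (2R)-2-[(S)-(allyloxy){3,5-dimethoxy-4-(triisopropylsilyloxy)phenyl}methyl]oxirane F5. Cross-metathesis of F5 with commercial 4-acetoxy-3-methoxystyrene (C=Cc1ccc(OC(C)=O)c(OC)c1; second-generation Grubbs catalyst, CH2Cl2, 40 °C) installs the E-styrene and should give 4-[(1E)-3-{(S)-[3,5-dimethoxy-4-(triisopropylsilyloxy)phenyl][(2R)-oxiran-2-yl]methoxy}prop-1-en-1-yl]-2-methoxyphenyl acetate F6. The Cp2TiCl/iodine cascade of step 8 applied to F6 passes through the C7'–TiCp2Cl C9–OTiCp2Cl tetrahydrofuran F7 and the C7' iodide F8 to 4-{(1R,3aS,4R,6aS)-4-[3,5-dimethoxy-4-(triisopropylsilyloxy)phenyl]tetrahydro-1H,3H-furo[3,4-c]furan-1-yl}-2-methoxyphenyl acetate F9. K2CO3 in MeOH at 0 °C removes the acetate and gives 15, which also makes step 9 unnecessary.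

Further compounds
F1 | step 8 | {(2R,3S,4S)-4-[4-(allyloxy)-3-methoxybenzyl]-2-[3,5-dimethoxy-4-(triisopropylsilyloxy)phenyl]tetrahydrofuran-3-yl}methanol | COc1cc([C@@H]2OC[C@@H](Cc3ccc(OCC=C)c(OC)c3)[C@H]2CO)cc(OC)c1O[Si](C(C)C)(C(C)C)C(C)C
F2 | step 3 | (R)-1-[3,5-dimethoxy-4-(triisopropylsilyloxy)phenyl]prop-2-en-1-yl acetate | CC(=O)O[C@H](C=C)c1cc(OC)c(O[Si](C(C)C)(C(C)C)C(C)C)c(OC)c1
F3 | step 3 | (R)-1-[3,5-dimethoxy-4-(triisopropylsilyloxy)phenyl]prop-2-en-1-ol | O[C@H](C=C)c1cc(OC)c(O[Si](C(C)C)(C(C)C)C(C)C)c(OC)c1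
F4 | step 3 | (S)-[3,5-dimethoxy-4-(triisopropylsilyloxy)phenyl][(2S)-oxiran-2-yl]methanol (threo) | O[C@H]([C@@H]1CO1)c1cc(OC)c(O[Si](C(C)C)(C(C)C)C(C)C)c(OC)c1
F5 | step 7 | (2R)-2-[(S)-(allyloxy){3,5-dimethoxy-4-(triisopropylsilyloxy)phenyl}methyl]oxirane | C=CCO[C@H]([C@H]1CO1)c1cc(OC)c(O[Si](C(C)C)(C(C)C)C(C)C)c(OC)c1
F6 | step 7 | 4-[(1E)-3-{(S)-[3,5-dimethoxy-4-(triisopropylsilyloxy)phenyl][(2R)-oxiran-2-yl]methoxy}prop-1-en-1-yl]-2-methoxyphenyl acetate | CC(=O)Oc1ccc(/C=C/CO[C@H]([C@H]2CO2)c2cc(OC)c(O[Si](C(C)C)(C(C)C)C(C)C)c(OC)c2)cc1OC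
F7 | step 7 | acetate analogue of 12: tetrahydrofuran with CH(TiCp2Cl)(4-acetoxy-3-methoxyphenyl) on C8' and CH2–O–TiCp2Cl on C8 | COc1cc([C@@H]2OC[C@@H](C([Ti](Cl)(C3C=CC=C3)C3C=CC=C3)c3ccc(OC(C)=O)c(OC)c3)[C@H]2CO[Ti](Cl)(C2C=CC=C2)C2C=CC=C2)cc(OC)c1O[Si](C(C)C)(C(C)C)C(C)C
F8 | step 7 | acetate analogue of 13: tetrahydrofuran with CH(I)(4-acetoxy-3-methoxyphenyl) on C8' and CH2–O–TiCp2Cl on C8 | COc1cc([C@@H]2OC[C@@H](C(I)c3ccc(OC(C)=O)c(OC)c3)[C@H]2CO[Ti](Cl)(C2C=CC=C2)C2C=CC=C2)cc(OC)c1O[Si](C(C)C)(C(C)C)C(C)C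
F9 | step 7 | 4-{(1R,3aS,4R,6aS)-4-[3,5-dimethoxy-4-(triisopropylsilyloxy)phenyl]tetrahydro-1H,3H-furo[3,4-c]furan-1-yl}-2-methoxyphenyl acetate | CC(=O)Oc1ccc([C@@H]2OC[C@@H]3[C@H]2CO[C@H]3c2cc(OC)c(O[Si](C(C)C)(C(C)C)C(C)C)c(OC)c2)cc1OC
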